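**Retrosynthetic overview**

1. Target ⇐ thermal 1,2-interchange of a trans-diaxial tertiary bromide/secondary chloride on ring A (cyclohexane) into the trans-diequatorial C3'–Br/C4'–Cl pair; the diaxial pair ⇐ ring A alkene (Cl+/H2O, then OH → Br).
2. Ring B (oxane) ⇐ closure of the O1–C6 bond: the C2 tertiary hydroxyl adds to a C6=CH2 alkene.
3. Enabling feature: O1 lies between two fully substituted carbons, and C6 with its methyl and ring A is a masked limonene isopropenyl unit. A tertiary radical/cation equivalent at C6 sits five atoms from the C2 oxygen (O1–C2–C3–C4–C5–C6), so a 6-exo chair closure is open.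
4. Seco-bromohydrin ⇐ (R)-limonene (ring A, C1', C6, its methyl, C5) + an (R)-epoxy tosylate from prenol (C4, C3, C2 and both methyls).
5. Order of ring formation: ring A from the chiral pool, ring B in the key step, ring A halogens last.

Key step: step 5

Locants: ring B = oxane, O1, C2 (two methyls), C3 (Br), C6 (methyl and ring A); ring A = cyclohexane, C1' (bonded to C6), C3' (Br), C4' (Cl, methyl).
Remark on the chemistry: direct anti addition of BrCl to the ring A alkene is expected to give the diaxial pair with both centres opposite to the target, so chlorine is brought in as the electrophile, bromide as the nucleophile, and the two halogens are then interchanged.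

**Step 1**
Reactants: 1 3-methylbut-2-en-1-ol (prenol)
Product: 2 (R)-(3,3-dimethyloxiran-2-yl)methanol
Conditions: Ti(OiPr)4 (5 mol %), D-(−)-diisopropyl tartrate (7 mol %), t-BuOOH, 4 Å MS, CH2Cl2, −20 °C; non-aqueous work-up
Reagents that add atoms: tert-butyl hydroperoxide, CC(C)(C)OO
Why: Sharpless asymmetric epoxidation; the D-(−)-tartrate ligand directs oxygen to the alkene face that gives the (R) epoxide carbon, the future C3 of ring B.

**Step 2**
Reactants: 2 (R)-(3,3-dimethyloxiran-2-yl)methanol
Product: 3 [(2R)-3,3-dimethyloxiran-2-yl]methyl 4-methylbenzenesulfonate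
Conditions: TsCl, Et3N, DMAP (cat.), CH2Cl2, 0 °C
Reagents that add atoms: 4-methylbenzenesulfonyl chloride, Cc1ccc(cc1)S(Cl)(=O)=O
Why: Sulfonylation of the primary alcohol gives an SN2-active electrophile and leaves the stereocentre untouched.

**Step 3**
Reactants: 4 (R)-(+)-limonene; 3 [(2R)-3,3-dimethyloxiran-2-yl]methyl 4-methylbenzenesulfonate
Product: 6 (3R)-2,2-dimethyl-3-{3-[(1R)-4-methylcyclohex-3-en-1-yl]but-3-en-1-yl}oxirane, via 10-lithiolimonene 5 (not isolated)
Conditions: n-BuLi, TMEDA, hexane, rt, 24 h; then THF, −78 °C, add 3, −78 → 0 °C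
Reagents that add atoms: none
Why: Allylic metalation of limonene at the isopropenyl methyl gives a 2-substituted allyllithium with two equivalent CH2 termini, and SN2 alkylation by the primary tosylate (faster than opening of the hindered trisubstituted epoxide at low temperature) should form the C4–C5 bond without touching either stereocentre.

**Step 4**
Reactants: 6 (3R)-2,2-dimethyl-3-{3-[(1R)-4-methylcyclohex-3-en-1-yl]but-3-en-1-yl}oxirane
Product: 7 (3S)-3-bromo-2-methyl-6-[(1R)-4-methylcyclohex-3-en-1-yl]hept-6-en-2-ol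
Conditions: Li2NiBr4, THF, 0 °C → rt; pH 7 buffer work-up
Reagents that add atoms: dilithium tetrabromonickelate, [Li+].[Li+].[Br-].[Br-].[Br-].[Br-].[Ni+2]
Why: Epoxide-to-bromohydrin opening; the soft bromide attacks the less substituted epoxide carbon by SN2 with inversion, which sets the (S) bromide (C3 of ring B) and leaves the tertiary alcohol at C2.

**Step 5**
Reactants: 7 (3S)-3-bromo-2-methyl-6-[(1R)-4-methylcyclohex-3-en-1-yl]hept-6-en-2-ol
Product: 8 (3S,6R)-3-bromo-2,2,6-trimethyl-6-[(1R)-4-methylcyclohex-3-en-1-yl]oxane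
Conditions: Co(salen) [C36H52CoN2O2, N,N'-bis(3,5-di-tert-butylsalicylidene)cyclohexane-1,2-diaminato cobalt, divalent cobalt] (3 mol %), N-fluoro-2,4,6-trimethylpyridinium tetrafluoroborate (1.3 equiv), PhSiH3 (1.2 equiv), PhCF3, 0 °C → rt
Reagents that add atoms: none
Why: A cobalt hydride of trivalent cobalt transfers a hydrogen atom to the CH2 terminus of the 1,1-disubstituted alkene; the tertiary C6 radical is captured by cobalt and oxidised to an alkylcobalt species of tetravalent cobalt, a tertiary cation equivalent that the C2 hydroxyl attacks to form the O1–C6 bond. The closest known reaction type is the cobalt salen-catalysed radical-polar crossover hydroalkoxylation of unactivated alkenols, which is Markovnikov-selective and tolerates tertiary alcohols and alkyl bromides. Ring B closes in the 6-exo mode through a chair. The new C6 stereocentre is controlled by the C3 bromine (equatorial in the chair) together with the axial methyl at C2: the large cyclohexenyl group avoids the position syn-axial to that methyl, so it should end equatorial and trans to bromine while the new methyl ends axial, which is the (6R) configuration. The step needs site selectivity for the 1,1-disubstituted alkene over the trisubstituted ring A alkene, secured by the preference of hydrogen atom transfer for the less substituted alkene and by the intramolecular trap. It also needs the C1' centre next to the reacting carbon to survive, secured by neutral conditions that avoid a free cation and its elimination toward C1'.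

**Step 6**
Reactants: 8 (3S,6R)-3-bromo-2,2,6-trimethyl-6-[(1R)-4-methylcyclohex-3-en-1-yl]oxane
Product: 9 (1S,2S,4R)-4-[(2R,5S)-5-bromo-2,6,6-trimethyloxan-2-yl]-2-chloro-1-methylcyclohexan-1-ol
Conditions: trichloroisocyanuric acid (0.35 equiv), acetone/H2O (5:1), 0 °C
Reagents that add atoms: trichloroisocyanuric acid, ClN1C(=O)N(Cl)C(=O)N(Cl)C1=O; water, O
Why: Chlorohydrin formation; Cl+ should add axially to C3' on the face anti to the equatorial oxanyl group and water should open the chloronium/β-chloro cation at the tertiary C4' (Markovnikov, trans-diaxial), the pattern known for limonene halohydrins.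

**Step 7**
Reactants: 9 (1S,2S,4R)-4-[(2R,5S)-5-bromo-2,6,6-trimethyloxan-2-yl]-2-chloro-1-methylcyclohexan-1-ol
Product: 10 (3S,6R)-3-bromo-6-[(1R,3S,4S)-4-bromo-3-chloro-4-methylcyclohexyl]-2,2,6-trimethyloxane
Conditions: 1-bromo-N,N,2-trimethylprop-1-en-1-amine (1.3 equiv), CH2Cl2, −20 °C → rt
Reagents that add atoms: 1-bromo-N,N,2-trimethylprop-1-en-1-amine, CC(C)=C(Br)N(C)C
Why: Neutral tertiary alcohol-to-bromide exchange with an α-bromoenamine (Ghosez-type reagent); the alkoxy-iminium group ionises with help of the antiperiplanar axial chlorine and bromide returns axially to C4' anti to chlorine (retention), while the acid-labile di-tertiary ether of ring B is not exposed to HBr.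

**Step 8**
Reactants: 10 (3S,6R)-3-bromo-6-[(1R,3S,4S)-4-bromo-3-chloro-4-methylcyclohexyl]-2,2,6-trimethyloxane
Product: 11 deoxycaespitol, (3S,6R)-3-bromo-6-[(1R,3R,4R)-3-bromo-4-chloro-4-methylcyclohexyl]-2,2,6-trimethyloxane
Conditions: MeNO2 (0.05 M), 2,6-di-tert-butyl-4-methylpyridine (0.1 equiv), 70 °C
Reagents that add atoms: none
Why: Diaxial → diequatorial rearrangement of a vicinal dihalide, known for trans-diaxial steroidal dihalides including bromochlorides: the axial tertiary C4'–Br ionises with the antiperiplanar C3'–Cl to a chloronium bromide ion pair, bromide shifts on its own face to C3' and chlorine closes onto C4' on the other face, so both centres invert to (3'R,4'R); the product has the stronger tertiary C–Cl/secondary C–Br pair and cannot re-ionise without the all-axial chair, so the interchange should act as a funnel.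

**Compound list**

1 | 3-methylbut-2-en-1-ol (prenol) | CC(C)=CCO | starting material
2 | (R)-(3,3-dimethyloxiran-2-yl)methanol | OC[C@H]1OC1(C)C | intermediate
3 | [(2R)-3,3-dimethyloxiran-2-yl]methyl 4-methylbenzenesulfonate | Cc1ccc(cc1)S(=O)(=O)OC[C@H]1OC1(C)C | intermediate
4 | (R)-(+)-limonene, (4R)-1-methyl-4-(prop-1-en-2-yl)cyclohex-1-ene | C=C(C)[C@@H]1CCC(C)=CC1 | starting material
5 | 10-lithiolimonene, {2-[(1R)-4-methylcyclohex-3-en-1-yl]prop-2-en-1-yl}lithium (TMEDA complex, not isolated) | [Li]CC(=C)[C@@H]1CCC(C)=CC1 | intermediate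
6 | (3R)-2,2-dimethyl-3-{3-[(1R)-4-methylcyclohex-3-en-1-yl]but-3-en-1-yl}oxirane | C=C(CC[C@H]1OC1(C)C)[C@@H]2CCC(C)=CC2 | intermediate
7 | (3S)-3-bromo-2-methyl-6-[(1R)-4-methylcyclohex-3-en-1-yl]hept-6-en-2-ol | C=C(CC[C@H](Br)C(C)(C)O)[C@@H]1CCC(C)=CC1 | intermediate
8 | (3S,6R)-3-bromo-2,2,6-trimethyl-6-[(1R)-4-methylcyclohex-3-en-1-yl]oxane | CC1(C)O[C@@](C)([C@@H]2CCC(C)=CC2)CC[C@@H]1Br | intermediate
9 | (1S,2S,4R)-4-[(2R,5S)-5-bromo-2,6,6-trimethyloxan-2-yl]-2-chloro-1-methylcyclohexan-1-ol (OH and Cl trans-diaxial) | CC1(C)O[C@@](C)([C@@H]2CC[C@](C)(O)[C@@H](Cl)C2)CC[C@@H]1Br | intermediate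
10 | (3S,6R)-3-bromo-6-[(1R,3S,4S)-4-bromo-3-chloro-4-methylcyclohexyl]-2,2,6-trimethyloxane (tertiary Br and secondary Cl trans-diaxial) | CC1(C)O[C@@](C)([C@@H]2CC[C@](C)(Br)[C@@H](Cl)C2)CC[C@@H]1Br | intermediate
11 | deoxycaespitol, (3S,6R)-3-bromo-6-[(1R,3R,4R)-3-bromo-4-chloro-4-methylcyclohexyl]-2,2,6-trimethyloxane | CC1(C)O[C@@](C)([C@@H]2CC[C@@](C)(Cl)[C@H](Br)C2)CC[C@@H]1Br | target

**Step count**

Total: 8 steps. Longest linear sequence: 8 steps (prenol → 11); 6 steps from limonene.

**Steps most likely to fail**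

Step 8. The tertiary bromide may lose HBr through the same ion pair that carries the interchange, or the interchange may stop at an equilibrium mixture. The fallback sets out from 8 and builds the diequatorial pair by substitution instead of rearrangement.
- Syn-dihydroxylation (OsO4 cat., NMO, acetone/H2O) on the ring A face anti to the oxanyl group should give (1R,2S,4R)-4-[(2R,5S)-5-bromo-2,6,6-trimethyloxan-2-yl]-1-methylcyclohexane-1,2-diol F1; the minor syn-face diol is removed.
- SOCl2/Et3N gives the cyclic sulfite F2, and RuCl3 (cat.)/NaIO4 oxidises it to the cyclic sulfate F3.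
- LiBr in THF opens F3 at the secondary carbon with inversion to the lithium sulfate monoester F4.
- H2SO4 (cat.)/H2O/THF releases the diequatorial bromohydrin (1R,2R,4R)-2-bromo-4-[(2R,5S)-5-bromo-2,6,6-trimethyloxan-2-yl]-1-methylcyclohexan-1-ol F5.
- Stereoretentive chlorodehydroxylation (SOCl2, TiCl4 cat., CH2Cl2, −78 → 0 °C; front-side collapse of the chlorosulfite) converts F5 into the tertiary chloride, and the route is rejoined at 11.

Step 5. Attack on the wrong face of C6 (a chair with axial bromine), reversible hydrogen atom transfer that moves the alkene toward C1', or capture of the cation equivalent by fluoride may erode the outcome. The fallback sets out from 7 and uses ionic oxymercuration. Hg(OCOCF3)2 in THF at 0 °C, then aqueous NaCl, should give the chloromercurial chloro{[(2R,5S)-5-bromo-6,6-dimethyl-2-[(1R)-4-methylcyclohex-3-en-1-yl]oxan-2-yl]methyl}mercury F6. Oxymercuration is reversible, so the C6 epimers can equilibrate, and the organomercurial can be purified as a solid. NaBH4/NaOH then replaces mercury by hydrogen, and the route is rejoined at 8.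

Step 4. Bromide may attack the tertiary epoxide carbon, or Lewis acid-induced hydride shift may give a ketone. The fallback sets out from 6. Acid-catalysed hydrolysis (HClO4 cat., THF/H2O, 0 °C; water enters at the tertiary carbon, so the secondary centre is retained) gives (3R)-2-methyl-6-[(1R)-4-methylcyclohex-3-en-1-yl]hept-6-ene-2,3-diol F7. SOCl2/Et3N converts it into the cyclic sulfite (5R)-4,4-dimethyl-5-{3-[(1R)-4-methylcyclohex-3-en-1-yl]but-3-en-1-yl}-1,3,2-dioxathiolane 2-oxide F8. LiBr in DMF at 70 °C opens F8 at the secondary carbon with inversion, and aqueous acid work-up releases the bromohydrin, so the route is rejoined at 7.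

**Further compounds**

F1 | step 8 | (1R,2S,4R)-4-[(2R,5S)-5-bromo-2,6,6-trimethyloxan-2-yl]-1-methylcyclohexane-1,2-diol | CC1(C)O[C@@](C)([C@@H]2CC[C@@](C)(O)[C@@H](O)C2)CC[C@@H]1Br
F2 | step 8 | cyclic sulfite of F1 (mixture at sulfur) | CC1(C)O[C@@](C)([C@@H]2CC[C@@]3(C)OS(=O)O[C@H]3C2)CC[C@@H]1Br
F3 | step 8 | cyclic sulfate of F1 | CC1(C)O[C@@](C)([C@@H]2CC[C@@]3(C)OS(=O)(=O)O[C@H]3C2)CC[C@@H]1Br
F4 | step 8 | lithium (1R,2R,4R)-2-bromo-4-[(2R,5S)-5-bromo-2,6,6-trimethyloxan-2-yl]-1-methylcyclohexyl sulfate | CC1(C)O[C@@](C)([C@@H]2CC[C@@](C)(OS(=O)(=O)[O-])[C@H](Br)C2)CC[C@@H]1Br.[Li+]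
F5 | step 8 | (1R,2R,4R)-2-bromo-4-[(2R,5S)-5-bromo-2,6,6-trimethyloxan-2-yl]-1-methylcyclohexan-1-ol | CC1(C)O[C@@](C)([C@@H]2CC[C@@](C)(O)[C@H](Br)C2)CC[C@@H]1Br
F6 | step 5 | chloro{[(2R,5S)-5-bromo-6,6-dimethyl-2-[(1R)-4-methylcyclohex-3-en-1-yl]oxan-2-yl]methyl}mercury | CC1(C)O[C@@](C[Hg]Cl)([C@@H]2CCC(C)=CC2)CC[C@@H]1Br
F7 | step 4 | (3R)-2-methyl-6-[(1R)-4-methylcyclohex-3-en-1-yl]hept-6-ene-2,3-diol | C=C(CC[C@@H](O)C(C)(C)O)[C@@H]1CCC(C)=CC1
F8 | step 4 | (5R)-4,4-dimethyl-5-{3-[(1R)-4-methylcyclohex-3-en-1-yl]but-3-en-1-yl}-1,3,2-dioxathiolane 2-oxide (mixture at sulfur) | C=C(CC[C@H]1OS(=O)OC1(C)C)[C@@H]2CCC(C)=CC2
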